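**Retrosynthetic overview**

- The last step is acetylation of O13. The key disconnection is C1–C2: the array O2–C2 / C1 / C15(=C17)–C16(=O) of the five-membered lactone (O2, C2, C1, C15, C16) is the retron of a carbonyl 2-(acyl)allylation. This is the bond a cembrane synthase makes, here with C2 as an enal carbon and C1 as an allyl terminus.
- Enabling feature: O13 sits 1,3 to C1 across C14, so C16 can first be carried by O13 in a six-membered lactone (O13, C13, C14, C1, C15, C16) that is not in the target. This temporary ring holds C14 cis to C16 on C1=C15 and lets 13S direct C1 and, through the chair, C2. The new C2 alkoxide then takes C16 over and frees O13.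
- The open chain is farnesol: C2–C13 with C18–C20 are C1–C12 of (2E,6E)-farnesol, so both E-olefins are bought. C13 is oxidised with SeO2, C11/C12 are set by Sharpless epoxidation, C14/C1 come from an allylboration that sets C13, and C15–C17 come from 2-(bromomethyl)acrylic acid.
- Ring order: oxirane (step 3), temporary six-membered lactone by ring-closing metathesis (step 9), 14-membered carbocycle (step 10). In that same flask the lactone contracts from six to five members by O13→O2 acyl shift; no ring is made afterwards.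

Key step: step 10

Remark: atoms carry cembrane numbers (ring C1–C14, C15 lactone α-carbon, C16 carbonyl, C17 methylene, C18–C20 the methyls on C4, C8, C12). The SMILES is read as 1R,2S,3E,7E,11R,12S,13S: trans-fused lactone, trans-epoxide, 13-acetate threo to the epoxide.

**Route**

Step 1
Reactants: 1 (2E,6E)-farnesol
Product: 2 (2E,6E)-farnesyl acetate
Conditions: Ac2O, pyridine, DMAP (cat.), CH2Cl2, 0 °C to rt
Reagents that add atoms: acetic anhydride CC(=O)OC(C)=O
Why: Nucleophile-catalysed O-acetylation blocks the C2 hydroxyl, so that the C13 alcohol made next is the only free allylic alcohol.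

Step 2
Reactants: 2 (2E,6E)-farnesyl acetate
Product: 3 (2E,6E,10E)-12-hydroxyfarnesyl acetate
Conditions: SeO2 (0.3 equiv), t-BuOOH (3 equiv), salicylic acid (cat.), CH2Cl2, rt
Reagents that add atoms: tert-butyl hydroperoxide CC(C)(C)OO; selenium dioxide O=[Se]=O (catalytic oxygen carrier)
Why: Allylic oxidation by SeO2 (ene reaction, then 2,3-sigmatropic shift) is selective for the (E)-methyl group of the terminal, most electron-rich trisubstituted olefin and should give the E-allylic alcohol, whose carbinol carbon becomes C13.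

Step 3
Reactants: 3 (2E,6E,10E)-12-hydroxyfarnesyl acetate
Product: 4 (2E,6E)-9-[(2R,3R)-3-(hydroxymethyl)-3-methyloxiran-2-yl]-3,7-dimethylnona-2,6-dien-1-yl acetate
Conditions: Ti(OiPr)4 (10 mol%), D-(−)-diethyl tartrate (12 mol%), t-BuOOH, 4 Å molecular sieves, CH2Cl2, −20 °C
Reagents that add atoms: tert-butyl hydroperoxide CC(C)(C)OO
Why: Sharpless asymmetric epoxidation: with D-(−)-tartrate the titanium-bound allylic alcohol is epoxidised on the face that gives the (2R,3R)-epoxy alcohol, which is C11 and C12 as in the target, while the acetate-blocked and the isolated olefin do not react.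

Step 4
Reactants: 4 (2E,6E)-9-[(2R,3R)-3-(hydroxymethyl)-3-methyloxiran-2-yl]-3,7-dimethylnona-2,6-dien-1-yl acetate
Product: 5 (2E,6E)-9-[(2R,3S)-3-formyl-3-methyloxiran-2-yl]-3,7-dimethylnona-2,6-dien-1-yl acetate
Conditions: TEMPO (cat.), PhI(OAc)2, CH2Cl2, rt
Reagents that add atoms: none
Why: Oxoammonium (TEMPO) oxidation of the primary alcohol stops at the aldehyde and spares epoxide and olefins; the α-carbon is fully substituted, so nothing can epimerise.

Step 5
Reactants: 5 (2E,6E)-9-[(2R,3S)-3-formyl-3-methyloxiran-2-yl]-3,7-dimethylnona-2,6-dien-1-yl acetate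
Product: 7 (2E,6E)-9-{(2R,3R)-3-[(1S)-1-hydroxybut-3-en-1-yl]-3-methyloxiran-2-yl}-3,7-dimethylnona-2,6-dien-1-yl acetate, via borinate 6 (not isolated)
Conditions: (−)-Ipc2B(allyl), Et2O, −78 °C; then NaBO3·4H2O, THF/H2O, rt
Reagents that add atoms: (−)-B-allyldiisopinocampheylborane C=CCB([C@@H]1C[C@@H]2C[C@H]([C@H]1C)C2(C)C)[C@@H]1C[C@@H]2C[C@H]([C@H]1C)C2(C)C
Why: Brown allylboration through a six-membered chair transition state: the reagent made from (+)-α-pinene adds allyl to the Si face of the aldehyde, which sets 13S (threo to the epoxide), and the polar Felkin–Anh preference of the epoxy aldehyde (epoxide C–O anti to the incoming group, approach past the tied-back ring carbon and not the methyl) should point the same way.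

Step 6
Reactants: 7 (2E,6E)-9-{(2R,3R)-3-[(1S)-1-hydroxybut-3-en-1-yl]-3-methyloxiran-2-yl}-3,7-dimethylnona-2,6-dien-1-yl acetate
Product: 8 (2E,6E)-9-{(2R,3R)-3-[(1S)-1-hydroxybut-3-en-1-yl]-3-methyloxiran-2-yl}-3,7-dimethylnona-2,6-dien-1-ol
Conditions: K2CO3 (cat.), MeOH, 0 °C
Reagents that add atoms: none
Why: Base-catalysed methanolysis (transesterification) removes the primary allylic acetate; the C13 alkoxide cannot open the epoxide at its fully substituted carbon, so no Payne rearrangement is expected.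

Step 7
Reactants: 8 (2E,6E)-9-{(2R,3R)-3-[(1S)-1-hydroxybut-3-en-1-yl]-3-methyloxiran-2-yl}-3,7-dimethylnona-2,6-dien-1-ol
Product: 9 (2E,6E)-9-{(2R,3R)-3-[(1S)-1-hydroxybut-3-en-1-yl]-3-methyloxiran-2-yl}-3,7-dimethylnona-2,6-dienal
Conditions: MnO2 (activated, excess), CH2Cl2, rt
Reagents that add atoms: none
Why: MnO2 oxidises only the allylic primary alcohol, so the C2 enal should form with retention of the 3E geometry while the secondary C13 alcohol stays free for acylation.

Step 8
Reactants: 9 (2E,6E)-9-{(2R,3R)-3-[(1S)-1-hydroxybut-3-en-1-yl]-3-methyloxiran-2-yl}-3,7-dimethylnona-2,6-dienal; 10 2-(bromomethyl)prop-2-enoic acid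
Product: 12 (1S)-1-{(2S,3R)-3-[(3E,7E)-3,7-dimethyl-9-oxonona-3,7-dien-1-yl]-2-methyloxiran-2-yl}but-3-en-1-yl 2-(bromomethyl)prop-2-enoate, via acid chloride 11 (not isolated)
Conditions: 10, (COCl)2, DMF (cat.), CH2Cl2, 0 °C to rt, evaporate; then 9, 2,6-di-tert-butyl-4-methylpyridine, CH2Cl2, −20 °C to rt
Reagents that add atoms: none
Why: O-acylation of the hindered secondary alcohol by the acid chloride under a non-nucleophilic hindered pyridine, which traps HCl (epoxide spared) and cannot quaternise the allylic bromide; C13 is not touched.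

Step 9
Reactants: 12 (1S)-1-{(2S,3R)-3-[(3E,7E)-3,7-dimethyl-9-oxonona-3,7-dien-1-yl]-2-methyloxiran-2-yl}but-3-en-1-yl 2-(bromomethyl)prop-2-enoate
Product: 13 (6S)-3-(bromomethyl)-6-{(2S,3R)-3-[(3E,7E)-3,7-dimethyl-9-oxonona-3,7-dien-1-yl]-2-methyloxiran-2-yl}-5,6-dihydro-2H-pyran-2-one
Conditions: second-generation Grubbs catalyst (H2IMes)(PCy3)Cl2Ru=CHPh (5 mol%), CH2Cl2 (5 mM), 40 °C
Reagents that add atoms: none
Why: Ring-closing olefin metathesis between the terminal vinyl group and the acrylate methylene closes the six-membered unsaturated lactone (C1=C15, necessarily cis in the ring) with loss of ethylene, the trisubstituted olefins and the enal being far less reactive.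

Step 10
Reactants: 13 (6S)-3-(bromomethyl)-6-{(2S,3R)-3-[(3E,7E)-3,7-dimethyl-9-oxonona-3,7-dien-1-yl]-2-methyloxiran-2-yl}-5,6-dihydro-2H-pyran-2-one
Product: 16 (1R,2S,3E,7E,11R,12R,13S)-11,12-epoxy-13-hydroxycembra-3,7,15(17)-trien-16,2-olide, via allylchromium dichloride 14 (not isolated), via bridged lactone alkoxide 15 (not isolated)
Conditions: CrCl2 (8 equiv), THF, 13 added by syringe pump over 12 h (final 2 mM), rt, then 45 °C; sat. aq. NH4Cl
Reagents that add atoms: none
Why: CrCl2 converts the allylic bromide into allylchromium 14 (two one-electron transfers), whose ring carbon C1 adds to the C2 aldehyde through a closed six-membered chair transition state (Nozaki–Hiyama–Kishi-type carbonyl 2-(acyl)allylation; the closest known types are the chromium-mediated closure of medium and large carbocycles from 2-(bromomethyl)acrylates and enals and the Barbier allylation of aldehydes with 3-(bromomethyl)-unsaturated lactones), after which the chromium alkoxide 15 attacks C16 and the acyl group moves from O13 to O2. The 14-membered carbocycle closes by exo 1,2-addition to the carbonyl with allylic transposition (14-exo-trig at C2, C15=C17 emerging as the methylene), and the five-membered lactone arises by 5-exo-trig acyl transfer that opens the temporary six-membered lactone. C1 is controlled by C13: the new bond should form axially on the half-chair lactone, on the face anti to the pseudo-equatorial C13 side chain (4,6-trans, as in conjugate additions to 6-substituted 5,6-dihydropyran-2-ones), which from 13S gives 1R. C2 is controlled by C1 through the chair: the temporary ring holds C14 trans to CH2Cr, so C14 and C3 are both equatorial and the anti adduct, hence the trans-fused lactone with 2S, should result. The step needs ring closure over oligomerisation (slow addition, 2 mM), γ- over α-attack and 1,2- over 1,4-addition (both inherent in the cyclic transition state of allylchromium reagents with enals), survival of the epoxide (nothing more Lewis acidic than trivalent chromium chloride is present) and a complete acyl shift (five- over six-membered lactone, relief of the bridged bicycle).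

Step 11
Reactants: 16 (1R,2S,3E,7E,11R,12R,13S)-11,12-epoxy-13-hydroxycembra-3,7,15(17)-trien-16,2-olide
Product: 17 (1R,2S,3E,7E,11R,12S,13S)-13-acetoxy-11,12-epoxycembra-3,7,15(17)-trien-16,2-olide (CNP0146076.5)
Conditions: Ac2O, pyridine, DMAP (cat.), CH2Cl2, rt
Reagents that add atoms: acetic anhydride CC(=O)OC(C)=O
Why: Nucleophile-catalysed acyl transfer to the liberated secondary 13-hydroxyl, with retention at C13, completes the target (the C12 descriptor changes from R to S only because the priorities change).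

**Compound list**

1 | (2E,6E)-farnesol | OC/C=C(\C)CC/C=C(\C)CCC=C(C)C | starting material
2 | (2E,6E)-farnesyl acetate | CC(=O)OC/C=C(\C)CC/C=C(\C)CCC=C(C)C | intermediate
3 | (2E,6E,10E)-12-hydroxyfarnesyl acetate | CC(=O)OC/C=C(\C)CC/C=C(\C)CC/C=C(\C)CO | intermediate
4 | (2E,6E)-9-[(2R,3R)-3-(hydroxymethyl)-3-methyloxiran-2-yl]-3,7-dimethylnona-2,6-dien-1-yl acetate | CC(=O)OC/C=C(\C)CC/C=C(\C)CC[C@H]1O[C@]1(C)CO | intermediate
5 | (2E,6E)-9-[(2R,3S)-3-formyl-3-methyloxiran-2-yl]-3,7-dimethylnona-2,6-dien-1-yl acetate | CC(=O)OC/C=C(\C)CC/C=C(\C)CC[C@H]1O[C@]1(C)C=O | intermediate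
6 | diisopinocampheylborinate of alcohol 7 (not isolated) | CC(=O)OC/C=C(\C)CC/C=C(\C)CC[C@H]1O[C@]1(C)[C@@H](OB([C@@H]2C[C@@H]3C[C@H]([C@H]2C)C3(C)C)[C@@H]2C[C@@H]3C[C@H]([C@H]2C)C3(C)C)CC=C | intermediate
7 | (2E,6E)-9-{(2R,3R)-3-[(1S)-1-hydroxybut-3-en-1-yl]-3-methyloxiran-2-yl}-3,7-dimethylnona-2,6-dien-1-yl acetate | CC(=O)OC/C=C(\C)CC/C=C(\C)CC[C@H]1O[C@]1(C)[C@@H](O)CC=C | intermediate
8 | (2E,6E)-9-{(2R,3R)-3-[(1S)-1-hydroxybut-3-en-1-yl]-3-methyloxiran-2-yl}-3,7-dimethylnona-2,6-dien-1-ol | OC/C=C(\C)CC/C=C(\C)CC[C@H]1O[C@]1(C)[C@@H](O)CC=C | intermediate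
9 | (2E,6E)-9-{(2R,3R)-3-[(1S)-1-hydroxybut-3-en-1-yl]-3-methyloxiran-2-yl}-3,7-dimethylnona-2,6-dienal | O=C/C=C(\C)CC/C=C(\C)CC[C@H]1O[C@]1(C)[C@@H](O)CC=C | intermediate
10 | 2-(bromomethyl)prop-2-enoic acid | C=C(CBr)C(=O)O | starting material
11 | 2-(bromomethyl)prop-2-enoyl chloride (not isolated) | C=C(CBr)C(Cl)=O | intermediate
12 | (1S)-1-{(2S,3R)-3-[(3E,7E)-3,7-dimethyl-9-oxonona-3,7-dien-1-yl]-2-methyloxiran-2-yl}but-3-en-1-yl 2-(bromomethyl)prop-2-enoate | O=C/C=C(\C)CC/C=C(\C)CC[C@H]1O[C@]1(C)[C@@H](OC(=O)C(=C)CBr)CC=C | intermediate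
13 | (6S)-3-(bromomethyl)-6-{(2S,3R)-3-[(3E,7E)-3,7-dimethyl-9-oxonona-3,7-dien-1-yl]-2-methyloxiran-2-yl}-5,6-dihydro-2H-pyran-2-one | O=C/C=C(\C)CC/C=C(\C)CC[C@H]1O[C@]1(C)[C@@H]2CC=C(CBr)C(=O)O2 | intermediate
14 | allylchromium dichloride from 13, trivalent chromium on C17 (not isolated) | O=C/C=C(\C)CC/C=C(\C)CC[C@H]1O[C@]1(C)[C@@H]2CC=C(C[Cr](Cl)Cl)C(=O)O2 | intermediate
15 | (1R,2S,11R,12S,13S) 14-membered carbocycle with C16 still on O13 (six-membered lactone bridging C13 and C1), C2 alkoxide on trivalent chromium (not isolated) | Cl[Cr](Cl)O[C@H]1/C=C(\C)CC/C=C(\C)CC[C@H]2O[C@]2(C)[C@@H]2C[C@@H]1C(=C)C(=O)O2 | intermediate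
16 | (1R,2S,3E,7E,11R,12R,13S)-11,12-epoxy-13-hydroxycembra-3,7,15(17)-trien-16,2-olide | C=C1C(=O)O[C@H]2/C=C(\C)CC/C=C(\C)CC[C@H]3O[C@]3(C)[C@@H](O)C[C@H]12 | intermediate
17 | (1R,2S,3E,7E,11R,12S,13S)-13-acetoxy-11,12-epoxycembra-3,7,15(17)-trien-16,2-olide | C=C1C(=O)O[C@H]2/C=C(\C)CC/C=C(\C)CC[C@H]3O[C@]3(C)[C@@H](OC(C)=O)C[C@H]12 | target

**Step count**

Total: 11 steps. Longest linear sequence: 11 steps (1 to 17); acid 10 is bought and enters in step 8.

**Steps most likely to fail**

Step 10 (key step). Bimolecular coupling or protonation of the allylchromium may outrun the slow closure of the 14-membered ring, or the ring may close on the wrong face of C1 if the tether overrides the bias of the lactone ring. The fallback sets out from 13 and replaces the reductive organochromium by an isolable boron nucleophile under catalyst control. Borylation of the allylic bromide (B2pin2, Pd2(dba)3, DMSO, rt) gives the allylboronate F1. Under dilution (toluene, 2 mM) a chiral phosphoric acid (the matching enantiomer of TRIP, 3,3′-bis(2,4,6-triisopropylphenyl)-1,1′-binaphthyl-2,2′-diyl hydrogen phosphate) catalyses the intramolecular allylboration. The catalyst chooses the aldehyde face and the ring-locked geometry fixes the anti course, which should give the macrocyclic pinacol borate F2. Hydrolytic work-up gives the hydroxy six-membered lactone F3, and catalytic DBU in CH2Cl2 shifts the acyl group from O13 to O2. The fallback comes back to the route at 16.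

Step 9. Metathesis of the electron-poor 1,1-disubstituted olefin may be slow enough for ionisation or cross-metathesis of the allylic bromide to take over, and the bromide may already be quaternised in step 8. The fallback sets out from 9 and carries C17 as a silyl ether. Commercial methyl 2-(hydroxymethyl)acrylate is silylated (TBSCl, imidazole) to methyl 2-[(tert-butyldimethylsilyloxy)methyl]prop-2-enoate F4 and saponified (LiOH) to the acid F5. Steglich esterification of 9 with F5 (DCC, DMAP) gives the ester F6. Ring-closing metathesis (second-generation Grubbs catalyst) gives the silyloxymethyl lactone F7, HF·pyridine gives the hydroxymethyl lactone F8, and Appel bromination (CBr4, PPh3) comes back to the route at 13.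

Step 5. Facial selectivity at the aldehyde may be poor if the bias of the epoxide opposes the reagent, or the Lewis-acidic borane may open the epoxide. The fallback sets out from 3, sets C13 before the epoxide exists and then inverts it. MnO2 gives the enal F9. (+)-Ipc2B(allyl), now under pure reagent control, gives the borinate F10 and after perborate work-up the 13R dienol F11. VO(acac)2/t-BuOOH epoxidises the allylic olefin syn to the hydroxyl with the A(1,2)-controlled erythro preference, to the erythro epoxy alcohol F12 (the 13-epimer of 7). Mitsunobu inversion (4-nitrobenzoic acid, PPh3, DIAD) gives the 13S 4-nitrobenzoate F13, and K2CO3/MeOH cleaves both esters. The fallback comes back to the route at 8.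

**Further compounds**

F1 | step 10 | (6S)-6-{(2S,3R)-3-[(3E,7E)-3,7-dimethyl-9-oxonona-3,7-dien-1-yl]-2-methyloxiran-2-yl}-3-[(4,4,5,5-tetramethyl-1,3,2-dioxaborolan-2-yl)methyl]-5,6-dihydro-2H-pyran-2-one | O=C/C=C(\C)CC/C=C(\C)CC[C@H]1O[C@]1(C)[C@@H]2CC=C(CB3OC(C)(C)C(C)(C)O3)C(=O)O2
F2 | step 10 | pinacol borate of the macrocyclic hydroxy six-membered lactone F3 | CC1(C)OB(O[C@H]2/C=C(\C)CC/C=C(\C)CC[C@H]3O[C@]3(C)[C@@H]3C[C@@H]2C(=C)C(=O)O3)OC1(C)C
F3 | step 10 | (1R,2S,11R,12S,13S) 14-membered carbocycle with free C2 hydroxyl and C16 on O13 (six-membered lactone bridging C13 and C1) | O[C@H]1/C=C(\C)CC/C=C(\C)CC[C@H]2O[C@]2(C)[C@@H]2C[C@@H]1C(=C)C(=O)O2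
F4 | step 9 | methyl 2-[(tert-butyldimethylsilyloxy)methyl]prop-2-enoate | C=C(CO[Si](C)(C)C(C)(C)C)C(=O)OC
F5 | step 9 | 2-[(tert-butyldimethylsilyloxy)methyl]prop-2-enoic acid | C=C(CO[Si](C)(C)C(C)(C)C)C(=O)O
F6 | step 9 | (1S)-1-{(2S,3R)-3-[(3E,7E)-3,7-dimethyl-9-oxonona-3,7-dien-1-yl]-2-methyloxiran-2-yl}but-3-en-1-yl 2-[(tert-butyldimethylsilyloxy)methyl]prop-2-enoate | O=C/C=C(\C)CC/C=C(\C)CC[C@H]1O[C@]1(C)[C@@H](OC(=O)C(=C)CO[Si](C)(C)C(C)(C)C)CC=C
F7 | step 9 | (6S)-3-[(tert-butyldimethylsilyloxy)methyl]-6-{(2S,3R)-3-[(3E,7E)-3,7-dimethyl-9-oxonona-3,7-dien-1-yl]-2-methyloxiran-2-yl}-5,6-dihydro-2H-pyran-2-one | O=C/C=C(\C)CC/C=C(\C)CC[C@H]1O[C@]1(C)[C@@H]2CC=C(CO[Si](C)(C)C(C)(C)C)C(=O)O2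
F8 | step 9 | (6S)-3-(hydroxymethyl)-6-{(2S,3R)-3-[(3E,7E)-3,7-dimethyl-9-oxonona-3,7-dien-1-yl]-2-methyloxiran-2-yl}-5,6-dihydro-2H-pyran-2-one | O=C/C=C(\C)CC/C=C(\C)CC[C@H]1O[C@]1(C)[C@@H]2CC=C(CO)C(=O)O2
F9 | step 5 | (2E,6E,10E)-3,7,11-trimethyl-12-oxododeca-2,6,10-trien-1-yl acetate | CC(=O)OC/C=C(\C)CC/C=C(\C)CC/C=C(\C)C=O
F10 | step 5 | diisopinocampheylborinate of dienol F11 | CC(=O)OC/C=C(\C)CC/C=C(\C)CC/C=C(\C)[C@H](OB([C@H]1C[C@H]2C[C@@H]([C@@H]1C)C2(C)C)[C@H]1C[C@H]2C[C@@H]([C@@H]1C)C2(C)C)CC=C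
F11 | step 5 | (2E,6E,10E,12R)-12-hydroxy-3,7,11-trimethylpentadeca-2,6,10,14-tetraen-1-yl acetate | CC(=O)OC/C=C(\C)CC/C=C(\C)CC/C=C(\C)[C@H](O)CC=C
F12 | step 5 | (2E,6E)-9-{(2R,3R)-3-[(1R)-1-hydroxybut-3-en-1-yl]-3-methyloxiran-2-yl}-3,7-dimethylnona-2,6-dien-1-yl acetate | CC(=O)OC/C=C(\C)CC/C=C(\C)CC[C@H]1O[C@]1(C)[C@H](O)CC=C
F13 | step 5 | (1S)-1-{(2S,3R)-3-[(3E,7E)-9-acetoxy-3,7-dimethylnona-3,7-dien-1-yl]-2-methyloxiran-2-yl}but-3-en-1-yl 4-nitrobenzoate | CC(=O)OC/C=C(\C)CC/C=C(\C)CC[C@H]1O[C@]1(C)[C@@H](OC(=O)c2ccc(cc2)[N+](=O)[O-])CC=C
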